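**Retrosynthetic overview**

- The target is (13E)-6β-acetoxy-7α-(3-methylbutanoyloxy)labda-8,13-dien-15-oic acid. Last come fluoride release of the acid, acetylation of O6 and isovaleroylation of O7 of a 6β,7α-diol.
- The diol comes from a 7-en-6-one. Its extended dienolate is hydroxylated at C7 on the α-face, which moves the alkene to C8=C9 and erases the transient C9 centre; hydride then adds to C6 from the α-face. The enone comes from allylic oxidation at C6 of a labda-7,13E-dienoate.
- Key disconnection: C4–C5 and C9–C10. Ring A, then ring B, close in one proton-initiated cationic cascade of methyl (2E,6E,10E)-geranylgeranoate, itself made by olefination of (5E,9E)-farnesylacetone.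
- Feature on which the strategy rests: the trans-fused decalin (rings A and B) with gem-dimethyl C4, 5α-H and 10β-methyl is the chair–chair fold of an all-E isoprenoid chain. The C13=C14 alkene conjugated to C15 is too electron-poor to enter the cascade, so it is carried through as the side-chain enoate.

Key step: step 2

Assumption: labdane numbering and α/β descriptors are used; the target is read as 5α-H, 6β-acetoxy, 7α-(3-methylbutanoyloxy), 10β-methyl, 13E, and the (R)-configured proton donor is taken to give this normal series, as it does with related polyprenoids (its enantiomer would be used if the sense proved opposite).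

**Route**

Step 1
Reactants: 1 (5E,9E)-farnesylacetone; 2 trimethyl phosphonoacetate
Product: 4 methyl (2E,6E,10E)-geranylgeranoate, via sodium phosphonate carbanion 3 (not isolated)
Conditions: NaH, THF, 0 °C; then 1, 0 to 60 °C; silica gel chromatography to remove the 2Z isomer
Reagents that add atoms: none
Why: Horner–Wadsworth–Emmons olefination of a methyl ketone, in which reversible addition of carbanion 3 favours the E-enoate (ester trans to the longer chain) and the minor 2Z isomer is separable on silica, while the two existing E alkenes are untouched.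

Step 2
Reactants: 4 methyl (2E,6E,10E)-geranylgeranoate
Product: 6 methyl (13E)-labda-7,13-dien-15-oate of the 5α-H/9α-H/10β-methyl series, via tertiary C8 cation 5 (not isolated)
Conditions: (R)-2-(2-fluorobenzyloxy)-2'-hydroxy-1,1'-binaphthyl (2.2 equiv), SnCl4 (2 equiv), toluene, −78 °C, 2–3 d; AgNO3–silica gel chromatography
Reagents that add atoms: none
Why: Lewis-acid-assisted chiral Brønsted acid polyene cyclization, the enantioselective form of the proton-initiated bicyclization known for ester-terminated polyprenoids: the SnCl4-bound phenol delivers its proton to C3 of the terminal isopropylidene group, C5 of the C5=C10 alkene bonds to C4, C9 of the C8=C9 alkene bonds to C10, and the resulting tertiary cation 5 loses its axial 7α-hydrogen to give the C7=C8 alkene. Ring A closes first and ring B second, each as a 6-endo-trig closure through a chair. C5 (α-H) and C10 (β-methyl) arise from anti addition across the E C5=C10 alkene and C9 (α-H, β side chain) from anti addition across the E C8=C9 alkene, so the relative configuration is dictated by the all-E geometry in a chair–chair fold and the absolute sense by the face of the terminal alkene that the (R)-binaphthyl proton donor can reach. The step needs the cascade to stop after two rings, which the substrate secures because the ester-conjugated C13=C14 alkene is too electron-poor to attack cation 5; SnCl4 is used in excess since the ester carbonyl ties up part of it. It also needs proton loss from C7 and not from C9 or C17, which rests only on the accessibility of the axial 7α-H, so the 8(17)- and 8(9)-ene isomers must be expected as by-products and are removed on AgNO3-impregnated silica.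

Step 3
Reactants: 6 methyl (13E)-labda-7,13-dien-15-oate
Product: 7 (13E)-labda-7,13-dien-15-oic acid
Conditions: LiOH·H2O, THF/MeOH/H2O, 50 °C; then cold 1 M HCl to pH 3
Reagents that add atoms: lithium hydroxide, [Li+].[OH-]
Why: Saponification (acyl–oxygen cleavage) of the methyl ester is done here because no other ester is yet present; hydroxide is not basic enough to move the enoate or the C7=C8 alkene, and no stereocentre is touched.

Step 4
Reactants: 7 (13E)-labda-7,13-dien-15-oic acid
Product: 8 2-(trimethylsilyl)ethyl (13E)-labda-7,13-dien-15-oate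
Conditions: 2-(trimethylsilyl)ethanol, DCC, DMAP (0.1 equiv), CH2Cl2, 0 °C to rt
Reagents that add atoms: 2-(trimethylsilyl)ethanol, C[Si](C)(C)CCO
Why: Steglich esterification installs an ester that fluoride can later remove without touching the acetate and the isovalerate, under neutral conditions that leave both alkenes and all stereocentres alone.

Step 5
Reactants: 8 2-(trimethylsilyl)ethyl (13E)-labda-7,13-dien-15-oate
Product: 9 2-(trimethylsilyl)ethyl (13E)-6-oxolabda-7,13-dien-15-oate
Conditions: CrO3, 3,5-dimethylpyrazole, CH2Cl2, −20 °C
Reagents that add atoms: chromium trioxide, O=[Cr](=O)=O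
Why: Chromium-mediated allylic oxidation: C6 is the only allylic methylene of the electron-rich C7=C8 alkene (C9–H is tertiary and shielded, C17 is a methyl group, and the positions allylic to the enoate are deactivated), so the conjugated 7-en-6-one should form without creating or disturbing a stereocentre.

Step 6
Reactants: 9 2-(trimethylsilyl)ethyl (13E)-6-oxolabda-7,13-dien-15-oate
Product: 11 2-(trimethylsilyl)ethyl (13E)-7α-hydroxy-6-oxolabda-8,13-dien-15-oate, via potassium 6,8-dienolate 10 (not isolated)
Conditions: KOtBu (1.05 equiv), THF, −78 to −20 °C; then 2-(phenylsulfonyl)-3-phenyloxaziridine, −78 °C; AcOH quench at −78 °C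
Reagents that add atoms: 2-(phenylsulfonyl)-3-phenyloxaziridine, O=S(=O)(c1ccccc1)N1OC1c1ccccc1
Why: Enolate hydroxylation with an N-sulfonyloxaziridine (Davis oxidation) through the extended dienolate: equilibrating γ-deprotonation removes the axial 9α-H (erasing C9, while the C5–H between two quaternary carbons stays) to give the endocyclic dienolate 10, which takes the electrophilic oxygen at its α-carbon C7 from the α-face because the β-face is covered by the axial 10β- and 4β-methyl groups, so the 7α-hydroxyl is set and the alkene lands at C8=C9.

Step 7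
Reactants: 11 2-(trimethylsilyl)ethyl (13E)-7α-hydroxy-6-oxolabda-8,13-dien-15-oate
Product: 12 2-(trimethylsilyl)ethyl (13E)-6β,7α-dihydroxylabda-8,13-dien-15-oate
Conditions: NaBH4, CeCl3·7H2O, MeOH, −40 °C; water work-up
Reagents that add atoms: none
Why: Luche-type borohydride reduction is fast and weakly basic, so the sensitive ketol is not tautomerized and the enoate ester is not reduced; hydride reaches C6 from the α-face because the β-face is blocked by the syn-axial 10β- and 4β-methyl groups, which sets the axial 6β-hydroxyl trans to O7.

Step 8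
Reactants: 12 2-(trimethylsilyl)ethyl (13E)-6β,7α-dihydroxylabda-8,13-dien-15-oate
Product: 13 2-(trimethylsilyl)ethyl (13E)-6β-hydroxy-7α-(3-methylbutanoyloxy)labda-8,13-dien-15-oate
Conditions: isovaleryl chloride (1.1 equiv), pyridine, CH2Cl2, −20 to 0 °C
Reagents that add atoms: 3-methylbutanoyl chloride, CC(C)CC(Cl)=O
Why: Site-selective O-acylation: the allylic 7α-OH is far more accessible than the 6β-OH, which sits under two syn-axial methyl groups, and the trans-diaxial arrangement of the two oxygens rules out later acyl migration.

Step 9
Reactants: 13 2-(trimethylsilyl)ethyl (13E)-6β-hydroxy-7α-(3-methylbutanoyloxy)labda-8,13-dien-15-oate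
Product: 14 2-(trimethylsilyl)ethyl (13E)-6β-acetoxy-7α-(3-methylbutanoyloxy)labda-8,13-dien-15-oate
Conditions: Ac2O, DMAP, Et3N, CH2Cl2, 40 °C
Reagents that add atoms: acetic anhydride, CC(=O)OC(C)=O
Why: DMAP-catalysed acetylation (nucleophilic acyl-transfer catalysis) is the standard way to esterify a hindered secondary alcohol, and the 6β-OH is the only free hydroxyl left, so no selectivity question arises and no stereocentre is touched.

Step 10
Reactants: 14 2-(trimethylsilyl)ethyl (13E)-6β-acetoxy-7α-(3-methylbutanoyloxy)labda-8,13-dien-15-oate
Product: 15 (13E)-6β-acetoxy-7α-(3-methylbutanoyloxy)labda-8,13-dien-15-oic acid (CNP0328312.2)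
Conditions: Bu4NF, THF, 0 °C to rt; then cold 0.5 M HCl
Reagents that add atoms: none
Why: Fluoride-induced fragmentation of the 2-(trimethylsilyl)ethyl ester (attack at silicon, loss of ethylene) frees the carboxylic acid under conditions that should not hydrolyse the hindered acetate and isovalerate, and no stereocentre is affected.

**Compound list**

1 | (5E,9E)-farnesylacetone, (5E,9E)-6,10,14-trimethylpentadeca-5,9,13-trien-2-one | CC(C)=CCC/C(C)=C/CC/C(C)=C/CCC(C)=O | starting material
2 | trimethyl phosphonoacetate | COC(=O)CP(=O)(OC)OC | starting material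
3 | sodium salt of trimethyl phosphonoacetate (phosphonate carbanion) | COC(=O)[CH-]P(=O)(OC)OC.[Na+] | intermediate
4 | methyl (2E,6E,10E)-geranylgeranoate, methyl (2E,6E,10E)-3,7,11,15-tetramethylhexadeca-2,6,10,14-tetraenoate | COC(=O)/C=C(C)/CC/C=C(C)/CC/C=C(C)/CCC=C(C)C | intermediate
5 | tertiary C8 carbocation of methyl (13E)-labd-13-en-15-oate (5α-H, 9α-H, 10β-methyl) | C1C[C+](C)[C@H](CC/C(C)=C/C(=O)OC)[C@@]2(C)CCCC(C)(C)[C@H]12 | intermediate
6 | methyl (13E)-labda-7,13-dien-15-oate (5α-H, 9α-H, 10β-methyl) | C1C=C(C)[C@H](CC/C(C)=C/C(=O)OC)[C@@]2(C)CCCC(C)(C)[C@H]12 | intermediate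
7 | (13E)-labda-7,13-dien-15-oic acid | C1C=C(C)[C@H](CC/C(C)=C/C(=O)O)[C@@]2(C)CCCC(C)(C)[C@H]12 | intermediate
8 | 2-(trimethylsilyl)ethyl (13E)-labda-7,13-dien-15-oate | C1C=C(C)[C@H](CC/C(C)=C/C(=O)OCC[Si](C)(C)C)[C@@]2(C)CCCC(C)(C)[C@H]12 | intermediate
9 | 2-(trimethylsilyl)ethyl (13E)-6-oxolabda-7,13-dien-15-oate | O=C1C=C(C)[C@H](CC/C(C)=C/C(=O)OCC[Si](C)(C)C)[C@@]2(C)CCCC(C)(C)[C@H]12 | intermediate
10 | potassium 6,8-dienolate of 9, potassium (13E)-15-oxo-15-[2-(trimethylsilyl)ethoxy]labda-6,8,13-trien-6-olate | [K+].[O-]C1=CC(C)=C(CC/C(C)=C/C(=O)OCC[Si](C)(C)C)[C@@]2(C)CCCC(C)(C)[C@H]12 | intermediate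
11 | 2-(trimethylsilyl)ethyl (13E)-7α-hydroxy-6-oxolabda-8,13-dien-15-oate | O=C1[C@@H](O)C(C)=C(CC/C(C)=C/C(=O)OCC[Si](C)(C)C)[C@@]2(C)CCCC(C)(C)[C@H]12 | intermediate
12 | 2-(trimethylsilyl)ethyl (13E)-6β,7α-dihydroxylabda-8,13-dien-15-oate | O[C@@H]1[C@@H](O)C(C)=C(CC/C(C)=C/C(=O)OCC[Si](C)(C)C)[C@@]2(C)CCCC(C)(C)[C@H]12 | intermediate
13 | 2-(trimethylsilyl)ethyl (13E)-6β-hydroxy-7α-(3-methylbutanoyloxy)labda-8,13-dien-15-oate | O[C@@H]1[C@@H](OC(=O)CC(C)C)C(C)=C(CC/C(C)=C/C(=O)OCC[Si](C)(C)C)[C@@]2(C)CCCC(C)(C)[C@H]12 | intermediate
14 | 2-(trimethylsilyl)ethyl (13E)-6β-acetoxy-7α-(3-methylbutanoyloxy)labda-8,13-dien-15-oate | CC(=O)O[C@@H]1[C@@H](OC(=O)CC(C)C)C(C)=C(CC/C(C)=C/C(=O)OCC[Si](C)(C)C)[C@@]2(C)CCCC(C)(C)[C@H]12 | intermediate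
15 | (13E)-6β-acetoxy-7α-(3-methylbutanoyloxy)labda-8,13-dien-15-oic acid (CNP0328312.2) | CC(=O)O[C@@H]1[C@@H](OC(=O)CC(C)C)C(C)=C(CC/C(C)=C/C(=O)O)[C@@]2(C)CCCC(C)(C)[C@H]12 | target

**Totals and risks**

Total step count: 10. Longest linear sequence: 10 steps (1 to 15).

Steps most likely to fail:

Step 2. The cascade may stop after the first ring or proceed with little asymmetric induction, because the ester competes for SnCl4, and the final proton may be lost in several directions. The fallback sets out from 4 and returns at 6; it gives up asymmetric protonation in favour of resolution. Compound 4 is treated with FSO3H in 2-nitropropane at −78 °C, the superacid protocol under which ester-terminated polyprenoids are known to close both rings. This should give the racemate, that is 6 together with its mirror image ent-methyl (13E)-labda-7,13-dien-15-oate F1. The two are separated by preparative chromatography on an amylose tris(3,5-dimethylphenylcarbamate) stationary phase and the route continues with 6.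

Step 6. Proton removal may occur at C17 or C5 instead of C9, oxygen may be transferred to C9 instead of C7, or the ketol may be oxidized further under the basic conditions. The fallback sets out from 9 and returns at 11; it replaces anionic oxygen transfer by osmylation of a neutral dienol ether. TMSCl/NaI/Et3N in MeCN, equilibrating conditions that favour the endocyclic diene, should convert 9 into 2-(trimethylsilyl)ethyl (13E)-6-(trimethylsilyloxy)labda-6,8,13-trien-15-oate F2. OsO4 (0.05 equiv) with NMO in acetone–water should then dihydroxylate only the enol ether C6=C7 bond from the α-face, the tetrasubstituted C8=C9 bond being too hindered, and the adduct collapses to ketol 11.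

Step 9. Acyl transfer to the 6β-OH may be too slow (two syn-axial methyl groups and the neighbouring 7α-ester), and forcing conditions may ionize the allylic 7-ester. The fallback sets out from 11 and returns at 14; it acylates a metal alkoxide instead of the neutral alcohol by reversing the order of events. Ketol 11 is esterified with isovaleryl chloride and pyridine to give 2-(trimethylsilyl)ethyl (13E)-7α-(3-methylbutanoyloxy)-6-oxolabda-8,13-dien-15-oate F3. This is reduced with LiAlH(OtBu)3 in THF at −78 to −20 °C (hydride from the α-face), and the 6β-aluminium alkoxide is trapped in the same flask with Ac2O and DMAP (reductive acetylation) to reach 14 directly.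

**Further compounds**

F1 | step 2 | ent-methyl (13E)-labda-7,13-dien-15-oate (5β-H, 9β-H, 10α-methyl) | C1C=C(C)[C@@H](CC/C(C)=C/C(=O)OC)[C@]2(C)CCCC(C)(C)[C@@H]12
F2 | step 6 | 2-(trimethylsilyl)ethyl (13E)-6-(trimethylsilyloxy)labda-6,8,13-trien-15-oate | C[Si](C)(C)OC1=CC(C)=C(CC/C(C)=C/C(=O)OCC[Si](C)(C)C)[C@@]2(C)CCCC(C)(C)[C@H]12
F3 | step 9 | 2-(trimethylsilyl)ethyl (13E)-7α-(3-methylbutanoyloxy)-6-oxolabda-8,13-dien-15-oate | O=C1[C@@H](OC(=O)CC(C)C)C(C)=C(CC/C(C)=C/C(=O)OCC[Si](C)(C)C)[C@@]2(C)CCCC(C)(C)[C@H]12
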